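**Retrosynthetic overview**
1. Feature: in the cyclohexenone ring (ring A), carbon C2 is bonded to three carbonyl-level carbons: ring C1, ring C3 and side-chain C1'. C2 is therefore the central carbon of a C3/C1' 1,3-diketone that has been acylated by C1. Ring bond C1–C2 is cut to an open-chain methyl 5,7-dioxo ester that already holds the C5 carbinol, as its TBS ether, at chain C3.
2. The diketone is cut between chain C5 and C6. This gives the kinetic methyl enolate of a 10-aryldecan-2-one and the acyl imidazole of the (S) half-ester, which comes from alkaloid-catalysed methanolysis of 3-silyloxyglutaric anhydride.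
3. The aryl ketone comes from 3,4-bis(benzyloxy)benzaldehyde and 8-bromooctanoic acid (Wittig, diimide, MeLi).
4. Ring order: the arene (ring B) is bought and ring A is the only ring made (step 8). The silyl and benzyl groups then come off under near-neutral conditions.

Key step: step 8

Assumption: in a 2-acylcyclohexane-1,3-dione the enol proton moves between O1 and O3 (with rotation of the acyl group) and so exchanges the two ring arms at C5, which makes the (5S) and (5R) drawings tautomers of one substance; C5 is therefore carried as a true (S) centre through all open-chain compounds (at no extra step, since the anhydride must be opened with methanol anyway), and the cyclised compounds are written as the tautomer that maps directly onto the given SMILES (former ketone carbon = enol C3, former ester carbon = keto C1), with no claim of lasting optical activity.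

**Step 1**
Reactants: 1 8-bromooctanoic acid
Product: 2 (7-carboxyheptyl)triphenylphosphonium bromide
Conditions: PPh3, MeCN, reflux
Reagents that add atoms: triphenylphosphine, c1ccc(cc1)P(c1ccccc1)c1ccccc1
Why: SN2 quaternisation of the phosphine by the primary bromide; the free acid does not interfere and the salt should crystallise.

**Step 2**
Reactants: 2 (7-carboxyheptyl)triphenylphosphonium bromide; 3 3,4-bis(benzyloxy)benzaldehyde
Product: 5 (8Z)-9-[3,4-bis(benzyloxy)phenyl]non-8-enoic acid (some 8E isomer is carried along), via sodium ylide carboxylate 4 (not isolated)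
Conditions: NaN(SiMe3)2 (2.1 equiv), THF, 0 °C; then 3, −78 °C to rt; aq HCl
Reagents that add atoms: none
Why: Wittig olefination with a non-stabilised, carboxylate-bearing ylide (one equivalent of base goes to the acid) should give mainly the Z-alkene, and the geometry does not matter because step 3 saturates the double bond.

**Step 3**
Reactants: 5 (8Z)-9-[3,4-bis(benzyloxy)phenyl]non-8-enoic acid
Product: 6 9-[3,4-bis(benzyloxy)phenyl]nonanoic acid
Conditions: TsNHNH2 (excess), NaOAc, DME/H2O, reflux
Reagents that add atoms: none
Why: Diimide reduction (concerted syn transfer of two hydrogens from HN=NH made in the flask) saturates the C=C bond and, unlike hydrogenation over palladium, cannot cleave the two aryl benzyl ethers.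

**Step 4**
Reactants: 6 9-[3,4-bis(benzyloxy)phenyl]nonanoic acid
Product: 8 10-[3,4-bis(benzyloxy)phenyl]decan-2-one, via dilithium gem-diolate 7 (not isolated)
Conditions: MeLi (2.2 equiv), THF, 0 °C; inverse quench into cold 1 M HCl
Reagents that add atoms: methyllithium, [Li]C
Why: In this organolithium addition to a lithium carboxylate, the gem-diolate persists until the quench, so the ketone is released only when no MeLi is left and tertiary-alcohol formation is held back.

**Step 5**
Reactants: 9 3-[(tert-butyldimethylsilyl)oxy]glutaric anhydride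
Product: 10 (3S)-3-[(tert-butyldimethylsilyl)oxy]-5-methoxy-5-oxopentanoic acid
Conditions: hydroquinidine anthraquinone-1,4-diyl diether, (DHQD)2AQN (0.3 equiv), MeOH (10 equiv), Et2O, −40 °C; aq citric acid wash
Reagents that add atoms: methanol, CO
Why: In this cinchona-alkaloid-catalysed desymmetrising methanolysis of a prochiral cyclic anhydride, the quinuclidine nitrogen activates MeOH in the chiral pocket so that one of the two enantiotopic carbonyls is attacked, which sets the only stereocentre (chain C3, future ring C5); the quinidine-derived catalyst is chosen by analogy with 3-alkylglutaric anhydrides, where the quinine series esterifies the opposite arm, and the sense of induction is to be checked against the commercially available (3R) enantiomer.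

**Step 6**
Reactants: 10 (3S)-3-[(tert-butyldimethylsilyl)oxy]-5-methoxy-5-oxopentanoic acid
Product: 11 methyl (3S)-3-[(tert-butyldimethylsilyl)oxy]-5-(1H-imidazol-1-yl)-5-oxopentanoate
Conditions: CDI (1.1 equiv), CH2Cl2, rt; cold water wash, dry, concentrate, use crude
Reagents that add atoms: 1,1'-carbonyldiimidazole, O=C(n1ccnc1)n1ccnc1
Why: Acyl-imidazole formation with CDI, driven by loss of CO2, is neutral enough for the β-silyloxy ester, and the water wash removes imidazole (acidic N–H) and surplus CDI, both of which would consume enolate in step 7.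

**Step 7**
Reactants: 8 10-[3,4-bis(benzyloxy)phenyl]decan-2-one; 11 methyl (3S)-3-[(tert-butyldimethylsilyl)oxy]-5-(1H-imidazol-1-yl)-5-oxopentanoate
Product: 13 methyl (3S)-15-[3,4-bis(benzyloxy)phenyl]-3-[(tert-butyldimethylsilyl)oxy]-5,7-dioxopentadecanoate, via lithium enolate 12 (not isolated)
Conditions: 8 (2.1 equiv) added to LiN(iPr)2 (commercial solution, 2.05 equiv), THF, −78 °C; then 11 (1 equiv), −78 °C; AcOH quench at −78 °C
Reagents that add atoms: none
Why: In this crossed Claisen-type C-acylation of a kinetic lithium enolate, the amide base deprotonates the methyl side of 8 at −78 °C, the enolate attacks the acyl imidazole much faster than the methyl ester, the second equivalent of enolate takes up the acidic proton of the new diketone (the ketone so regenerated is recovered), and the cold acidic quench prevents early ring closure or β-elimination, so C3 is untouched.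

**Step 8**
Reactants: 13 methyl (3S)-15-[3,4-bis(benzyloxy)phenyl]-3-[(tert-butyldimethylsilyl)oxy]-5,7-dioxopentadecanoate
Product: 16 (5S)-2-{9-[3,4-bis(benzyloxy)phenyl]nonanoyl}-5-[(tert-butyldimethylsilyl)oxy]-3-hydroxycyclohex-2-en-1-one, via potassium diketonate 14 (not isolated), via potassium triketonate 15 (not isolated)
Conditions: KOtBu (1.05 equiv, slow addition), THF, 0 °C to rt (40 °C if slow); cold aq KHSO4
Reagents that add atoms: none
Why: The base is consumed at once by the chain C6 methylene between the two ketones to give 14, whose central carbon (future C2) adds to the ester carbonyl (future C1); loss of methoxide completes ring bond C1–C2, and the methoxide then deprotonates the new tricarbonyl to 15, which pulls the otherwise reversible sequence towards the ring. The closest known reaction type is the Dieckmann-type (intramolecular Claisen) cyclisation of δ-keto esters and 5,7-dioxo esters to cyclohexane-1,3-diones. Ring A closes in the favoured 6-(enolexo)-exo-trig mode (counting the C6=C7 enolate), and competing closure through the diketonate oxygen to a six-membered enol lactone is reversible, because the released methoxide reopens that activated ester, so this material also drains into 15. No stereocentre is created: the silyloxy carbon comes from 10 and takes part in no bond change, although from here on its two ring arms differ only in the position of the enol. The selectivity needed is C-acylation ahead of E1cB loss of the silyloxy group (β to both the ester and the chain C5 ketone) and ahead of aromatisation of the product. It is secured by adding only one equivalent of base, so that chain C2–H and C4–H never meet free strong base, by the fact that 14 and 15 would have to become dianions to eliminate, and by the known tolerance of the CO–CH2–CH(OSi)–CH2–CO2Me array for stabilised-anion chemistry such as keto-phosphonate olefination.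

**Step 9**
Reactants: 16 (5S)-2-{9-[3,4-bis(benzyloxy)phenyl]nonanoyl}-5-[(tert-butyldimethylsilyl)oxy]-3-hydroxycyclohex-2-en-1-one
Product: 17 (5S)-2-{9-[3,4-bis(benzyloxy)phenyl]nonanoyl}-3,5-dihydroxycyclohex-2-en-1-one
Conditions: HF·pyridine, extra pyridine, THF, 0 °C to rt (plastic vessel); pH 5–6 buffer work-up, bath below 30 °C
Reagents that add atoms: none
Why: Fluoride-driven cleavage of the secondary silyl ether (Si–F bond formation) in a pyridine-buffered, cold medium should free the carbinol without dehydrating the β-hydroxy ketone to the 2-acylresorcinol, and the benzyl ethers are inert.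

**Step 10**
Reactants: 17 (5S)-2-{9-[3,4-bis(benzyloxy)phenyl]nonanoyl}-3,5-dihydroxycyclohex-2-en-1-one
Product: 18 (5S)-2-[9-(3,4-dihydroxyphenyl)nonanoyl]-3,5-dihydroxycyclohex-2-en-1-one (target)
Conditions: H2 (1 atm), 10% Pd/C (acid-free), EtOAc, rt; filter under argon, concentrate below 30 °C
Reagents that add atoms: none
Why: Catalytic hydrogenolysis of the two aryl benzyl ethers in a neutral solvent should leave the hydrogen-bonded enolised tricarbonyl (a vinylogous acid) and the non-benzylic secondary alcohol untouched, and the air-sensitive catechol is unveiled last.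

**Compound list**
1 | 8-bromooctanoic acid | OC(=O)CCCCCCCBr | starting material
2 | (7-carboxyheptyl)triphenylphosphonium bromide | [Br-].OC(=O)CCCCCCC[P+](c1ccccc1)(c1ccccc1)c1ccccc1 | intermediate
3 | 3,4-bis(benzyloxy)benzaldehyde | O=Cc1ccc(OCc2ccccc2)c(OCc3ccccc3)c1 | starting material
4 | sodium 8-(triphenylphosphoranylidene)octanoate | [Na+].[O-]C(=O)CCCCCCC=P(c1ccccc1)(c1ccccc1)c1ccccc1 | intermediate
5 | (8Z)-9-[3,4-bis(benzyloxy)phenyl]non-8-enoic acid | OC(=O)CCCCCC/C=C\c1ccc(OCc2ccccc2)c(OCc3ccccc3)c1 | intermediate
6 | 9-[3,4-bis(benzyloxy)phenyl]nonanoic acid | OC(=O)CCCCCCCCc1ccc(OCc2ccccc2)c(OCc3ccccc3)c1 | intermediate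
7 | dilithium 10-[3,4-bis(benzyloxy)phenyl]decane-2,2-diolate | [Li+].[Li+].CC([O-])([O-])CCCCCCCCc1ccc(OCc2ccccc2)c(OCc3ccccc3)c1 | intermediate
8 | 10-[3,4-bis(benzyloxy)phenyl]decan-2-one | CC(=O)CCCCCCCCc1ccc(OCc2ccccc2)c(OCc3ccccc3)c1 | intermediate
9 | 3-[(tert-butyldimethylsilyl)oxy]glutaric anhydride | O=C1CC(O[Si](C)(C)C(C)(C)C)CC(=O)O1 | starting material
10 | (3S)-3-[(tert-butyldimethylsilyl)oxy]-5-methoxy-5-oxopentanoic acid | OC(=O)C[C@H](O[Si](C)(C)C(C)(C)C)CC(=O)OC | intermediate
11 | methyl (3S)-3-[(tert-butyldimethylsilyl)oxy]-5-(1H-imidazol-1-yl)-5-oxopentanoate | O=C(n1ccnc1)C[C@H](O[Si](C)(C)C(C)(C)C)CC(=O)OC | intermediate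
12 | lithium 10-[3,4-bis(benzyloxy)phenyl]dec-1-en-2-olate | [Li+].[O-]C(=C)CCCCCCCCc1ccc(OCc2ccccc2)c(OCc3ccccc3)c1 | intermediate
13 | methyl (3S)-15-[3,4-bis(benzyloxy)phenyl]-3-[(tert-butyldimethylsilyl)oxy]-5,7-dioxopentadecanoate | O=C(CCCCCCCCc1ccc(OCc2ccccc2)c(OCc3ccccc3)c1)CC(=O)C[C@H](O[Si](C)(C)C(C)(C)C)CC(=O)OC | intermediate
14 | potassium salt of 13, deprotonated at chain C6 | [K+].O=C(CCCCCCCCc1ccc(OCc2ccccc2)c(OCc3ccccc3)c1)[CH-]C(=O)C[C@H](O[Si](C)(C)C(C)(C)C)CC(=O)OC | intermediate
15 | potassium salt of 16 (delocalised triketonate) | [K+].O=C(CCCCCCCCc1ccc(OCc2ccccc2)c(OCc3ccccc3)c1)C1=C([O-])C[C@H](O[Si](C)(C)C(C)(C)C)CC1=O | intermediate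
16 | (5S)-2-{9-[3,4-bis(benzyloxy)phenyl]nonanoyl}-5-[(tert-butyldimethylsilyl)oxy]-3-hydroxycyclohex-2-en-1-one | O=C(CCCCCCCCc1ccc(OCc2ccccc2)c(OCc3ccccc3)c1)C1=C(O)C[C@H](O[Si](C)(C)C(C)(C)C)CC1=O | intermediate
17 | (5S)-2-{9-[3,4-bis(benzyloxy)phenyl]nonanoyl}-3,5-dihydroxycyclohex-2-en-1-one | O=C(CCCCCCCCc1ccc(OCc2ccccc2)c(OCc3ccccc3)c1)C1=C(O)C[C@H](O)CC1=O | intermediate
18 | (5S)-2-[9-(3,4-dihydroxyphenyl)nonanoyl]-3,5-dihydroxycyclohex-2-en-1-one | O=C(CCCCCCCCc1ccc(O)c(O)c1)C1=C(O)C[C@H](O)CC1=O | target

Total step count: 10
Longest linear sequence: 8 (steps 1–4 and 7–10)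

**Steps most likely to fail**

Step 8. The stabilised diketonate may add too slowly to the unactivated methyl ester. On warming, proton exchange could then let E1cB loss of the silyloxy group, followed by aromatisation, overtake ring closure. The fallback sets out from 13 and returns at 16. It makes the same C1–C2 bond from an activated acyl donor under soft enolisation instead of from the ester. Me3SnOH in 1,2-dichloroethane at 60 °C should cleave the methyl ester to (3S)-15-[3,4-bis(benzyloxy)phenyl]-3-[(tert-butyldimethylsilyl)oxy]-5,7-dioxopentadecanoic acid F1. CDI in CH2Cl2 should convert this into (3S)-15-[3,4-bis(benzyloxy)phenyl]-3-[(tert-butyldimethylsilyl)oxy]-1-(1H-imidazol-1-yl)pentadecane-1,5,7-trione F2. MgCl2/Et3N in MeCN at 0 °C (C-acylation of a magnesium-chelated 1,3-dicarbonyl by an acyl imidazole) should then close ring A to 16 without any strong base.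

Step 7. The enolate may act as a base rather than a nucleophile, by α-deprotonating the acyl imidazole (with β-elimination) or by being quenched early by the product. It may also acylate on oxygen. In each case conversion stalls and ketone 8 is tied up. The fallback sets out from 10 and returns at 13. It replaces the acylation by aldol addition and oxidation, which needs only one equivalent of enolate. BH3·SMe2 in THF at 0 °C should reduce the free acid of 10 selectively to methyl (3S)-3-[(tert-butyldimethylsilyl)oxy]-5-hydroxypentanoate F3. Dess–Martin oxidation should give methyl (3S)-3-[(tert-butyldimethylsilyl)oxy]-5-oxopentanoate F4. Addition of enolate 12 at −78 °C should give methyl (3S)-15-[3,4-bis(benzyloxy)phenyl]-3-[(tert-butyldimethylsilyl)oxy]-5-hydroxy-7-oxopentadecanoate F5 as both C5 epimers, and a second Dess–Martin oxidation converges them on 13.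

Step 9. The freed β-hydroxy ketone may lose water under acid catalysis and aromatise during desilylation, work-up or chromatography, and it is exposed again in step 10. The fallback sets out from 16 and returns at 18. It reverses the order of the two deprotections, so that the labile carbinol appears only in the last operation and never meets the palladium catalyst or a second purification. Hydrogenolysis of 16 (H2, Pd/C, EtOAc, rt) should give (5S)-5-[(tert-butyldimethylsilyl)oxy]-2-[9-(3,4-dihydroxyphenyl)nonanoyl]-3-hydroxycyclohex-2-en-1-one F6. Et3N·3HF in MeCN under argon at rt should then convert F6 directly into 18.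

**Further compounds**
F1 | step 8 | (3S)-15-[3,4-bis(benzyloxy)phenyl]-3-[(tert-butyldimethylsilyl)oxy]-5,7-dioxopentadecanoic acid | O=C(CCCCCCCCc1ccc(OCc2ccccc2)c(OCc3ccccc3)c1)CC(=O)C[C@H](O[Si](C)(C)C(C)(C)C)CC(=O)O
F2 | step 8 | (3S)-15-[3,4-bis(benzyloxy)phenyl]-3-[(tert-butyldimethylsilyl)oxy]-1-(1H-imidazol-1-yl)pentadecane-1,5,7-trione | O=C(CCCCCCCCc1ccc(OCc2ccccc2)c(OCc3ccccc3)c1)CC(=O)C[C@H](O[Si](C)(C)C(C)(C)C)CC(=O)n1ccnc1
F3 | step 7 | methyl (3S)-3-[(tert-butyldimethylsilyl)oxy]-5-hydroxypentanoate | OCC[C@H](O[Si](C)(C)C(C)(C)C)CC(=O)OC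
F4 | step 7 | methyl (3S)-3-[(tert-butyldimethylsilyl)oxy]-5-oxopentanoate | O=CC[C@H](O[Si](C)(C)C(C)(C)C)CC(=O)OC
F5 | step 7 | methyl (3S)-15-[3,4-bis(benzyloxy)phenyl]-3-[(tert-butyldimethylsilyl)oxy]-5-hydroxy-7-oxopentadecanoate (both C5 epimers) | O=C(CCCCCCCCc1ccc(OCc2ccccc2)c(OCc3ccccc3)c1)CC(O)C[C@H](O[Si](C)(C)C(C)(C)C)CC(=O)OC
F6 | step 9 | (5S)-5-[(tert-butyldimethylsilyl)oxy]-2-[9-(3,4-dihydroxyphenyl)nonanoyl]-3-hydroxycyclohex-2-en-1-one | O=C(CCCCCCCCc1ccc(O)c(O)c1)C1=C(O)C[C@H](O[Si](C)(C)C(C)(C)C)CC1=O
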